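**Plan**

1. Retrosynthetic cuts, in this order: the C3–aroyl bond and the C1–prenyl bond (late lithiations); the C1–C2 bond of ring B (ring closure); the C5–C4 and C5–prenyl bonds; the two C8–CH3 bonds; ring A into 5-methylhex-4-enal and methyl vinyl ketone.
2. Forward: ring A (C1, C9, C5, C6, C7, C8) arises first as a cyclohexenone; C5 is made quaternary while C1=C8 is still an alkene; the second C8 methyl follows; ring B (C1–C2–C3–C4–C5–C9) is then closed by gold-catalysed addition of the C9=C1 silyl enol ether to C2 of a bromo-ynone arm (C4(=O)–C3≡C2–Br) on C5.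
3. Enabling feature: the C9 ketone of ring A is flanked by quaternary C5 and can enolise only towards C1, and the C4 carbonyl on C5 makes C2 a Michael terminus held 1,3-diaxial to C1 across ring A.
4. Helpers: the silyl group on the C9 enol oxygen (lost in the ring closure); bromine on C2 (holds the carboxylic oxidation level, exchanged for OMe in step 10, OMe removed in step 15); silyl ethers on the catechol (removed in step 15).
5. Stereochemistry: C7 from enamine catalysis (step 1); C5 by substrate control anti to the C7 prenyl group (step 4); C1 by the geometry of bridging (step 9) and retention in the bridgehead alkylation (step 11).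

Key step: step 9

Remark: locants C1–C9 are those of the bicyclo[3.3.1]nonane core of the target and are used for all intermediates; the enol drawn for the target (C2=O, C4–OH) and the enol formed in step 15 (C2–OH, C4=O) are tautomers of one compound; 5-methylhex-4-enal is taken as a purchasable aldehyde.

**Route**

Step 1
Reactants: 1 5-methylhex-4-enal; 2 but-3-en-2-one
Product: 4 (S)-4-(3-methylbut-2-en-1-yl)cyclohex-2-en-1-one, via keto aldehyde 3 (not isolated)
Conditions: (S)-2-[methoxy(diphenyl)methyl]pyrrolidine (5 mol%), ethyl 3,4-dihydroxybenzoate (20 mol%), neat, 4 °C; then LiOH (0.2 equiv), i-PrOH, rt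
Reagents that add atoms: none
Why: Enamine-catalysed Michael addition followed by intramolecular aldol condensation (Robinson-type annulation); on the usual shielding model the E-enamine of 1 is attacked by 2 on the face remote from the CPh2OMe group of the (S)-catalyst, which should set C7 as S, and ring closure turns the epimerisable α-centre into a stable γ-centre.

Step 2
Reactants: 4
Product: 6 (S)-3-methyl-4-(3-methylbut-2-en-1-yl)cyclohex-2-en-1-one, via silyl enol ether 5 (not isolated)
Conditions: MeMgBr, CuBr·SMe2 (5 mol%), Me3SiCl, THF, −78 °C; solvent exchange to DMSO; Pd(OAc)2 (10 mol%), O2 (1 atm), rt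
Reagents that add atoms: methylmagnesium bromide, C[Mg]Br (chlorotrimethylsilane, C[Si](C)(C)Cl, enters 5 only)
Why: Copper-catalysed conjugate addition with silyl trapping puts the first methyl on C8 anti to the C7 prenyl group, and Saegusa–Ito dehydrosilylation of 5 (β-hydride loss is possible only from C8) restores the C1=C8 enone without touching C7.

Step 3
Reactants: 6; 7 1-bromo-3-methylbut-2-ene (prenyl bromide)
Product: 8 3-methyl-4,6-diprenylcyclohex-2-en-1-one (C5 epimers)
Conditions: LiN(i-Pr)2, THF, −78 °C; then 7, −78 to 0 °C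
Reagents that add atoms: none
Why: Kinetic α'-deprotonation gives the cross-conjugated lithium dienolate at C5, which is alkylated by the allylic bromide (enolate SN2 alkylation); the C5 configuration is irrelevant because C5 is enolised again in step 4.

Step 4
Reactants: 8; 9 3-(trimethylsilyl)prop-2-ynal
Product: 11 O-silylated C5 aldol adduct, via lithium aldolate 10 (not isolated)
Conditions: LiN(i-Pr)2, THF, −78 °C; 9, −78 °C; then Me3SiCl, −78 to −20 °C
Reagents that add atoms: chlorotrimethylsilane, C[Si](C)(C)Cl
Why: Aldol addition of the tetrasubstituted C5 terminus of the dienolate (C5 is the only enolisable position while C1=C8 is an alkene) to the non-enolisable ynal builds the C5 quaternary centre; the C7 prenyl group, held pseudoaxial by allylic strain with the C8 methyl, should send the aldehyde to the opposite face so that C4 is trans to the C7 prenyl group, and silylation of 10 blocks retro-aldol cleavage (both carbinol epimers are carried on).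

Step 5
Reactants: 11
Product: 13 8,8-dimethyl hydroxy ketone, via silyl enol ether 12 (not isolated)
Conditions: MeMgBr, CuBr·SMe2 (10 mol%), Me3SiCl, THF/DMPU, −78 to −30 °C; then 1 M HCl, THF, 0 °C
Reagents that add atoms: methylmagnesium bromide, C[Mg]Br (chlorotrimethylsilane, C[Si](C)(C)Cl, enters 12 only)
Why: Chlorosilane-accelerated copper-catalysed conjugate addition to the β,β-disubstituted enone installs the second C8 methyl (no new stereocentre), and dilute acid cleaves both O–Si bonds of 12 while the C-silyl alkyne survives.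

Step 6
Reactants: 13
Product: 14 C5 (trimethylsilyl)ynone
Conditions: Dess–Martin periodinane, NaHCO3, CH2Cl2, 0 °C to rt
Reagents that add atoms: none
Why: Dess–Martin oxidation of the propargylic alcohol removes the carbinol stereocentre and gives a 1,3-diketone that cannot epimerise because C5 is quaternary.

Step 7
Reactants: 14
Product: 15 C5 bromo-ynone
Conditions: N-bromosuccinimide, AgNO3 (10 mol%), acetone, rt, dark
Reagents that add atoms: N-bromosuccinimide, O=C1CCC(=O)N1Br
Why: Silver-catalysed bromodesilylation of the alkynylsilane (through a silver acetylide) places the halogen that keeps C2 at the carboxylic oxidation level; the prenyl alkenes should not react with the reagent in dry acetone in the dark.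

Step 8
Reactants: 15
Product: 16 C9=C1 tert-butyldimethylsilyl enol ether
Conditions: t-BuMe2SiOTf, i-Pr2NEt, CH2Cl2, −78 to 0 °C
Reagents that add atoms: tert-butyldimethylsilyl trifluoromethanesulfonate, CC(C)(C)[Si](C)(C)OS(=O)(=O)C(F)(F)F
Why: Soft enolisation with a silyl triflate and a hindered amine; the C9 ketone has α-hydrogens only at C1 (C5 is quaternary) and the ynone has none, so only one silyl enol ether can form, and the non-nucleophilic base should spare the bromo-ynone.

Step 9
Reactants: 16
Product: 17 2-bromo-8,8-dimethyl-5,7-diprenylbicyclo[3.3.1]non-2-ene-4,9-dione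
Conditions: [(t-Bu)2(2-biphenylyl)P]Au(NCMe)SbF6 (5 mol%), acetone, H2O (2 equiv), rt
Reagents that add atoms: none
Why: The cationic monovalent gold complex coordinates the C2≡C3 bond of the bromo-ynone, the C9=C1 silyl enol ether adds through C1 to C2 anti to gold, water removes the silyl group from the resulting oxocarbenium ion and protodeauration of the C3–Au bond releases 17. The closest known reaction type is the gold-catalysed carbocyclisation of silyl enol ethers onto tethered alkynes and 1-haloalkynes (a Conia-ene-type reaction), which is established for bicyclo[3.3.1]nonenones. Ring B (C1–C2–C3–C4–C5–C9) closes in the 6-endo-dig mode. The only new stereocentre, bridgehead C1, is controlled by C5: the ynone arm can reach C1 only across the face of ring A on which it stands (1,3-diaxial bridging), so the C1 configuration follows from that of C5, itself set anti to C7 in step 4. The step needs attack at C2 instead of 5-exo attack at C3, C- instead of O-attack and silence of the two prenyl alkenes; the C4 carbonyl polarises the alkyne so that C2 is the Michael terminus, the silyl group masks the enol oxygen, and the enol ether is far more nucleophilic than a trisubstituted alkene and is held next to the alkyne. The bromine stays on C2 as a vinyl bromide and marks C2 for the oxygen brought in by step 10.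

Step 10
Reactants: 17
Product: 18 2-methoxy-8,8-dimethyl-5,7-diprenylbicyclo[3.3.1]non-2-ene-4,9-dione
Conditions: NaOMe (1.1 equiv), MeOH, 0 °C
Reagents that add atoms: sodium methoxide, [Na+].[O-]C
Why: Addition–elimination of methoxide at C2 of the β-bromo enone (a vinylogous acyl bromide) gives the vinylogous ester; a short reaction at 0 °C should avoid retro-Claisen opening of the non-enolisable C4/C9 diketone.

Step 11
Reactants: 18; 7
Product: 19 2-methoxy-8,8-dimethyl-1,5,7-triprenylbicyclo[3.3.1]non-2-ene-4,9-dione
Conditions: LiN(i-Pr)2, THF, −78 °C; then 7, −78 to −40 °C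
Reagents that add atoms: none
Why: Bridgehead deprotonation at C1 (α to the C9 ketone, next to the methoxy-bearing C2) and alkylation of the configurationally fixed bridgehead carbanion with retention, a substitution known for enol ethers of bicyclo[3.3.1]nonane-2,4,9-triones; C1 becomes quaternary with the configuration imposed by the ring.

Step 12
Reactants: 20 3,4-dihydroxybenzoic acid
Product: 21 tert-butyldimethylsilyl 3,4-bis(tert-butyldimethylsilyloxy)benzoate
Conditions: t-BuMe2SiCl, imidazole, DMF, rt
Reagents that add atoms: tert-butyldimethylsilyl chloride, CC(C)(C)[Si](C)(C)Cl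
Why: Exhaustive silylation of the two phenols and the acid under standard silyl chloride–imidazole conditions.

Step 13
Reactants: 21
Product: 22 3,4-bis(tert-butyldimethylsilyloxy)benzoyl chloride
Conditions: (COCl)2, DMF (cat.), CH2Cl2, 0 °C to rt
Reagents that add atoms: oxalyl chloride, O=C(Cl)C(=O)Cl
Why: Silyl esters are converted directly into acid chlorides by the Vilsmeier reagent from oxalyl chloride and DMF under neutral conditions, which leaves the aryl silyl ethers intact.

Step 14
Reactants: 19; 22
Product: 23 C3-aroylated methyl enol ether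
Conditions: lithium 2,2,6,6-tetramethylpiperidide, THF, −78 °C; then 22, −78 to −40 °C
Reagents that add atoms: none
Why: Vinylic lithiation at C3 (between the methoxy-bearing C2 and the C4 carbonyl) by the hindered amide and C-acylation with the aroyl chloride, as known for vinylogous esters of this bicyclic class; no stereocentre is affected.

Step 15
Reactants: 23
Product: 24 aristophenone A
Conditions: LiOH, H2O/1,4-dioxane (degassed, Ar), 90 °C; then 1 M HCl, 0 °C
Reagents that add atoms: lithium hydroxide, [Li+].[OH-]
Why: Hydroxide cleaves the two aryl silyl ethers and hydrolyses the vinylogous methyl ester by addition–elimination at C2 (the hydroxide oxygen becomes the enol oxygen), and acidification gives the enolised triketone; exclusion of air protects the catechol.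

**Compound list**

1 | 5-methylhex-4-enal | CC(C)=CCCC=O | starting material
2 | but-3-en-2-one (methyl vinyl ketone) | CC(=O)C=C | starting material
3 | (S)-2-(3-methylbut-2-en-1-yl)-5-oxohexanal | CC(C)=CC[C@@H](C=O)CCC(C)=O | intermediate
4 | (S)-4-(3-methylbut-2-en-1-yl)cyclohex-2-en-1-one | CC(C)=CC[C@@H]1CCC(=O)C=C1 | intermediate
5 | trans-3-methyl-4-(3-methylbut-2-en-1-yl)-1-(trimethylsilyloxy)cyclohex-1-ene, prenyl-bearing carbon as in 4 | CC(C)=CC[C@@H]1CCC(O[Si](C)(C)C)=C[C@H]1C | intermediate
6 | (S)-3-methyl-4-(3-methylbut-2-en-1-yl)cyclohex-2-en-1-one | CC(C)=CC[C@@H]1CCC(=O)C=C1C | intermediate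
7 | 1-bromo-3-methylbut-2-ene (prenyl bromide) | CC(C)=CCBr | starting material
8 | 3-methyl-4,6-bis(3-methylbut-2-en-1-yl)cyclohex-2-en-1-one, C7 as in 6, both C5 epimers | CC(C)=CC[C@@H]1CC(CC=C(C)C)C(=O)C=C1C | intermediate
9 | 3-(trimethylsilyl)prop-2-ynal | C[Si](C)(C)C#CC=O | starting material
10 | lithium alkoxide of the C5 aldol adduct of 8 and 9, carbinol arm trans to the C7 prenyl group, both carbinol epimers | CC(C)=CC[C@@H]1C[C@@](CC=C(C)C)(C([O-])C#C[Si](C)(C)C)C(=O)C=C1C.[Li+] | intermediate
11 | 3-methyl-4,6-bis(3-methylbut-2-en-1-yl)-6-[1-(trimethylsilyloxy)-3-(trimethylsilyl)prop-2-yn-1-yl]cyclohex-2-en-1-one, C5 arm trans to the C7 prenyl group, both carbinol epimers | CC(C)=CC[C@@H]1C[C@@](CC=C(C)C)(C(O[Si](C)(C)C)C#C[Si](C)(C)C)C(=O)C=C1C | intermediate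
12 | C9=C1 trimethylsilyl enol ether of the 8,8-dimethyl ketone, still carrying the O-silyl group on C4 | CC(C)=CC[C@@H]1C[C@@](CC=C(C)C)(C(O[Si](C)(C)C)C#C[Si](C)(C)C)C(O[Si](C)(C)C)=CC1(C)C | intermediate
13 | 6-[1-hydroxy-3-(trimethylsilyl)prop-2-yn-1-yl]-3,3-dimethyl-4,6-bis(3-methylbut-2-en-1-yl)cyclohexan-1-one, C5 arm trans to the C7 prenyl group, both carbinol epimers | CC(C)=CC[C@@H]1C[C@@](CC=C(C)C)(C(O)C#C[Si](C)(C)C)C(=O)CC1(C)C | intermediate
14 | 3,3-dimethyl-4,6-bis(3-methylbut-2-en-1-yl)-6-[3-(trimethylsilyl)prop-2-ynoyl]cyclohexan-1-one, acyl group trans to the C7 prenyl group | CC(C)=CC[C@@H]1C[C@@](CC=C(C)C)(C(=O)C#C[Si](C)(C)C)C(=O)CC1(C)C | intermediate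
15 | 6-(3-bromoprop-2-ynoyl)-3,3-dimethyl-4,6-bis(3-methylbut-2-en-1-yl)cyclohexan-1-one, acyl group trans to the C7 prenyl group | CC(C)=CC[C@@H]1C[C@@](CC=C(C)C)(C(=O)C#CBr)C(=O)CC1(C)C | intermediate
16 | 3-bromo-1-[2-(tert-butyldimethylsilyloxy)-4,4-dimethyl-1,5-bis(3-methylbut-2-en-1-yl)cyclohex-2-en-1-yl]prop-2-yn-1-one, configuration as in 15 | CC(C)=CC[C@@H]1C[C@@](CC=C(C)C)(C(=O)C#CBr)C(O[Si](C)(C)C(C)(C)C)=CC1(C)C | intermediate
17 | 2-bromo-8,8-dimethyl-5,7-bis(3-methylbut-2-en-1-yl)bicyclo[3.3.1]non-2-ene-4,9-dione, C7 prenyl on the face of ring A opposite to the C2–C4 bridge, absolute configuration as in 24 | CC(C)=CC[C@@H]1C[C@]2(CC=C(C)C)C(=O)[C@@H](C(Br)=CC2=O)C1(C)C | intermediate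
18 | 2-methoxy-8,8-dimethyl-5,7-bis(3-methylbut-2-en-1-yl)bicyclo[3.3.1]non-2-ene-4,9-dione, configuration as in 17 | CC(C)=CC[C@@H]1C[C@]2(CC=C(C)C)C(=O)[C@@H](C(OC)=CC2=O)C1(C)C | intermediate
19 | 2-methoxy-8,8-dimethyl-1,5,7-tris(3-methylbut-2-en-1-yl)bicyclo[3.3.1]non-2-ene-4,9-dione, configuration as in 24 | CC(C)=CC[C@@H]1C[C@]2(CC=C(C)C)C(=O)[C@@](CC=C(C)C)(C(OC)=CC2=O)C1(C)C | intermediate
20 | 3,4-dihydroxybenzoic acid | O=C(O)c1ccc(O)c(O)c1 | starting material
21 | tert-butyldimethylsilyl 3,4-bis(tert-butyldimethylsilyloxy)benzoate | CC(C)(C)[Si](C)(C)OC(=O)c1ccc(O[Si](C)(C)C(C)(C)C)c(O[Si](C)(C)C(C)(C)C)c1 | intermediate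
22 | 3,4-bis(tert-butyldimethylsilyloxy)benzoyl chloride | O=C(Cl)c1ccc(O[Si](C)(C)C(C)(C)C)c(O[Si](C)(C)C(C)(C)C)c1 | intermediate
23 | 3-[3,4-bis(tert-butyldimethylsilyloxy)benzoyl]-2-methoxy-8,8-dimethyl-1,5,7-tris(3-methylbut-2-en-1-yl)bicyclo[3.3.1]non-2-ene-4,9-dione, configuration as in 24 | CC(C)=CC[C@@H]1C[C@]2(CC=C(C)C)C(=O)[C@@](CC=C(C)C)(C(OC)=C(C(=O)c3ccc(O[Si](C)(C)C(C)(C)C)c(O[Si](C)(C)C(C)(C)C)c3)C2=O)C1(C)C | intermediate
24 | aristophenone A | CC(C)=CC[C@@H]1C[C@]2(CC=C(C)C)C(=O)[C@@](CC=C(C)C)(C(=O)C(C(=O)c3ccc(O)c(O)c3)=C2O)C1(C)C | target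

**Step count and risks**

Total step count: 15. Longest linear sequence: 13 (steps 1–11, 14, 15).

Steps most likely to fail:

1. Step 9. The ring closure may be diverted by 5-exo attack at C3, by bromine migration through a gold vinylidene, by cycloisomerisation involving a prenyl alkene, or by protodesilylation of the enol ether before the C–C bond forms. The fallback sets out from 8 and comes back at 18, and it replaces the tethered closure by a two-bond annulation. Copper-catalysed conjugate methyl addition to 8 (MeMgBr, CuBr·SMe2, Me3SiCl; then dilute HCl) would give 3,3-dimethyl-4,6-diprenylcyclohexanone F1. Trimethyl orthoformate and p-toluenesulfonic acid in methanol would give the more substituted methyl enol ether F2. Effenberger annulation with malonyl dichloride (KOH, BnEt3NCl, −10 °C) would acylate C5 anti to the C7 prenyl group and then close C1–C2 to give bicyclic trione F3. O-Methylation (dimethyl sulfate, K2CO3, acetone) would give 18 together with the regioisomeric enol ether F4, which would be removed by chromatography.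

2. Step 8. Enol silylation may fail through conjugate addition of the amine or of triflate to the bromo-ynone, or through slow enolisation at the neopentyl C1 methylene, so that the substrate decomposes before it is silylated. The fallback sets out from 15 and comes back at 18, and it needs neither the silyl enol ether nor gold. Sodium methoxide in methanol (2 equiv, 0 °C) would convert the bromo-ynone by twofold addition–elimination into the β,β-dimethoxy enone F5. KN(SiMe3)2 in THF (−78 to 0 °C) would then form the C1 enolate, the only one possible, which would add to C2 and expel methoxide (vinylogous Claisen condensation on an α-oxo ketene acetal) to give 18 directly.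

3. Step 11. The bridgehead alkylation may suffer from competing vinylic lithiation at C3 or from incomplete deprotonation at C1 next to the gem-dimethyl group. The fallback sets out from 18 and comes back at 19, and it blocks C3 first. Lithium 2,2,6,6-tetramethylpiperidide with Me3SiCl present (THF, −78 °C) would give the C3-silylated enol ether F6. LiN(i-Pr)2 and then 7 would alkylate the bridgehead to give the C1-prenylated silane F7. Bu4NF in THF would remove the silyl group and give 19.

**Further compounds**

F1 | step 9 | 3,3-dimethyl-4,6-bis(3-methylbut-2-en-1-yl)cyclohexan-1-one, C7 as in 6, both C5 epimers | CC(C)=CC[C@@H]1CC(CC=C(C)C)C(=O)CC1(C)C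
F2 | step 9 | 1-methoxy-5,5-dimethyl-2,4-bis(3-methylbut-2-en-1-yl)cyclohex-1-ene, C7 as in 6 | CC(C)=CC[C@@H]1CC(CC=C(C)C)=C(OC)CC1(C)C
F3 | step 9 | 8,8-dimethyl-5,7-bis(3-methylbut-2-en-1-yl)bicyclo[3.3.1]nonane-2,4,9-trione, configuration as in 17 | CC(C)=CC[C@@H]1C[C@]2(CC=C(C)C)C(=O)[C@@H](C(=O)CC2=O)C1(C)C
F4 | step 9 | enol-ether regioisomer of 18 with OMe on C4 and C2=O | CC(C)=CC[C@@H]1C[C@]2(CC=C(C)C)C(=O)[C@@H](C(=O)C=C2OC)C1(C)C
F5 | step 8 | 6-(3,3-dimethoxyprop-2-enoyl)-3,3-dimethyl-4,6-bis(3-methylbut-2-en-1-yl)cyclohexan-1-one, configuration as in 15 | CC(C)=CC[C@@H]1C[C@@](CC=C(C)C)(C(=O)C=C(OC)OC)C(=O)CC1(C)C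
F6 | step 11 | 2-methoxy-8,8-dimethyl-5,7-bis(3-methylbut-2-en-1-yl)-3-(trimethylsilyl)bicyclo[3.3.1]non-2-ene-4,9-dione | CC(C)=CC[C@@H]1C[C@]2(CC=C(C)C)C(=O)[C@@H](C(OC)=C([Si](C)(C)C)C2=O)C1(C)C
F7 | step 11 | 2-methoxy-8,8-dimethyl-1,5,7-tris(3-methylbut-2-en-1-yl)-3-(trimethylsilyl)bicyclo[3.3.1]non-2-ene-4,9-dione | CC(C)=CC[C@@H]1C[C@]2(CC=C(C)C)C(=O)[C@@](CC=C(C)C)(C(OC)=C([Si](C)(C)C)C2=O)C1(C)C
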